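**Retrosynthetic overview**

1. The saturated ring C1–C2–C3–C4–C4a–C8a is closed last, on a purchased benzene ring, by forming the C1–C8a bond from an acyclic aryl aldehyde; the C1 methyl group is added in the same flask (C1–CH3 disconnection through an o-quinone methide).
2. Enabling feature: the free phenol O8 on C8 is ortho to the ring-fusion carbon C8a that carries C1. The O8–C8–C8a–C1 unit is therefore a latent o-quinone methide, and the phenoxide can template attack of C8a on a C1 aldehyde, so ring closure ortho to the phenol rather than para to it (C5) is built in.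
3. The acyclic aldehyde has C1 masked as a dimethyl acetal; C2–O comes from oxazaborolidine reduction of the α-keto acetal, and C4–C4a from a Rh/diene asymmetric 1,4-addition of an aryl boronate to an E-enone.
4. The enone comes from (S)-citronellal (C11) by one-carbon degradation and aldol condensation; the end game is desilylation, peracetylation and selective removal of the phenolic acetate.
5. Ring order: aromatic ring (bought as methyl 3-bromo-5-hydroxybenzoate), then the carbocycle in step 9.

Key step: step 9

Remark: locants follow the tetralin core of the target: C1 (CH–CH3), C2 (CH–OAc), C3, C4 (CH bearing the side chain), C4a/C8a (ring fusion), C5–C8 aromatic (C6 carries C19H2OAc, C8 the phenol), C11 = side-chain stereocentre. The target is (1S,2S,4S,11S): C1-Me trans to C2-O, C2-O cis to the C4 side chain. The sense of induction quoted for the Rh/diene catalyst is assigned by analogy and would be confirmed on the first run; the oxazaborolidine enantiomer that leads to 2S would be identified on the first run of step 6.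

**Route**

Step 1
Reactants: 1 (S)-citronellal [(3S)-3,7-dimethyloct-6-enal]
Product: 3 (2S)-2,6-dimethylhept-5-enal, via piperidine enamine 2 (not isolated)
Conditions: piperidine (1.2 equiv), K2CO3, Et2O, 0 °C → rt; filter, strip excess amine; then CuCl (10 mol%), O2 (1 atm), MeCN, 0 °C → rt
Reagents that add atoms: dioxygen O=O
Why: Condensation gives the E-enamine, whose C=C bond is cleaved by copper-catalysed aerobic enamine oxygenation to release C1 as N-formylpiperidine; the stereocentre lies outside the enamine π-system and should emerge unchanged as the (S)-α-carbon of 3.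

Step 2
Reactants: 3 (2S)-2,6-dimethylhept-5-enal; 4 1,1-dimethoxypropan-2-one
Product: 7 (3E,5S)-1,1-dimethoxy-5,9-dimethyldeca-3,8-dien-2-one, via aldol adduct 5 (not isolated), via aldol mesylate 6 (not isolated)
Conditions: LDA (1.05 equiv), 4, THF, −78 °C; add 3, −78 °C; then MsCl, Et3N, −78 → 0 °C
Reagents that add atoms: none
Why: Aldol addition of the kinetic lithium enolate of 4 (only its methyl group is enolisable) to 3, then E1cB elimination of the mesylate, is a two-stage aldol condensation that should give the E-enone under conditions too mild to epimerise the adjacent stereocentre.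

Step 3
Reactants: 8 methyl 3-bromo-5-hydroxybenzoate
Product: 9 methyl 3-bromo-5-(methoxymethoxy)benzoate
Conditions: MOMCl, i-Pr2NEt, CH2Cl2, 0 °C → rt
Reagents that add atoms: chloromethyl methyl ether COCCl
Why: O-Alkylation of the phenol (Williamson-type MOM protection) masks the acidic OH for the boron and hydride steps with a group that is later removed together with the acetal.

Step 4
Reactants: 9 methyl 3-bromo-5-(methoxymethoxy)benzoate
Product: 10 methyl 3-(methoxymethoxy)-5-(4,4,5,5-tetramethyl-1,3,2-dioxaborolan-2-yl)benzoate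
Conditions: B2pin2, Pd(dppf)Cl2 (3 mol%), KOAc, 1,4-dioxane, 85 °C
Reagents that add atoms: bis(pinacolato)diboron CC1(C)OB(OC1(C)C)B1OC(C)(C)C(C)(C)O1
Why: Miyaura borylation of the aryl bromide (oxidative addition, acetate-assisted transmetalation, reductive elimination) should tolerate the ester and the MOM ether.

Step 5
Reactants: 7 (3E,5S)-1,1-dimethoxy-5,9-dimethyldeca-3,8-dien-2-one; 10 aryl pinacol boronate (1.5 equiv)
Product: 11 methyl 3-[(4S,5S)-1,1-dimethoxy-5,9-dimethyl-2-oxodec-8-en-4-yl]-5-(methoxymethoxy)benzoate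
Conditions: [RhCl(C2H4)2]2 (2.5 mol%), (S,S)-Ph-bod* (5.5 mol%), aq. K3PO4 (0.5 equiv), 1,4-dioxane/H2O 10:1, 40 °C
Reagents that add atoms: none
Why: Hayashi–Miyaura reaction: the aryl–Rh(I) species adds 1,4 to the E-enone and the oxa-π-allyl rhodium is protonated by water; the benzylic centre C4 (S) is set by the chiral diene (the ligand enantiomer that gives 4S is used), which should override the neighbouring C11 centre.

Step 6
Reactants: 11 β-aryl α-keto acetal
Product: 12 methyl 3-[(2S,4S,5S)-2-hydroxy-1,1-dimethoxy-5,9-dimethyldec-8-en-4-yl]-5-(methoxymethoxy)benzoate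
Conditions: Me-CBS (20 mol%, whichever enantiomer delivers 2S), catecholborane (1.8 equiv), toluene, −78 → −40 °C; MeOH, aq. NaHCO3
Reagents that add atoms: none
Why: Corey–Bakshi–Shibata reduction: the ketone binds the oxazaborolidine anti to the bulkier dimethoxymethyl group and hydride is delivered from the coordinated borane, which should set C2 (S) by catalyst control; catecholborane does not hydroborate the trisubstituted alkene at this temperature.

Step 7
Reactants: 12 α-hydroxy acetal ester
Product: 13 (2S,4S,5S)-4-[3-(hydroxymethyl)-5-(methoxymethoxy)phenyl]-1,1-dimethoxy-5,9-dimethyldec-8-en-2-ol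
Conditions: LiAlH4 (1.5 equiv), THF, 0 °C; Fieser work-up
Reagents that add atoms: none
Why: Hydride reduction of the methyl ester to the benzylic alcohol (C19) at a stage where acetal, MOM ether and alkene are inert.

Step 8
Reactants: 13 diol acetal
Product: 15 (2S,4S,5S)-2-[(tert-butyldimethylsilyl)oxy]-4-[3-{[(tert-butyldimethylsilyl)oxy]methyl}-5-hydroxyphenyl]-5,9-dimethyldec-8-enal, via bis-silyl ether 14 (not isolated)
Conditions: TBSOTf (2.4 equiv), 2,6-lutidine, CH2Cl2, −78 → 0 °C; then 2,2'-bipyridyl, TMSOTf (4 equiv), 0 °C → rt; H2O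
Reagents that add atoms: tert-butyldimethylsilyl triflate CC(C)(C)[Si](C)(C)OS(=O)(=O)C(F)(F)F; water O
Why: Silylation of both alcohols is followed in the same flask by silyl triflate/pyridine-base activation of the two O,O-acetals (dimethyl acetal to a pyridinium salt, aryl MOM ether to an aryl silyl ether); water then releases the aldehyde and the free phenol while the alkyl TBS ethers survive, and no stereocentre is touched.

Step 9
Reactants: 15 phenol aldehyde
Product: 19 (5S,7S,8S)-7-[(tert-butyldimethylsilyl)oxy]-3-{[(tert-butyldimethylsilyl)oxy]methyl}-8-methyl-5-[(2S)-6-methylhept-5-en-2-yl]-5,6,7,8-tetrahydronaphthalen-1-ol, via salicyl alcohol 16 (not isolated), via benzylic carbonate 17 (not isolated), via o-quinone methide 18 (not isolated)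
Conditions: MgBr2·OEt2 (1.5 equiv), Et3N (1.5 equiv), CH2Cl2, −20 °C → rt; then Boc2O (1.1 equiv), 0 °C; then MeMgBr (5 equiv, Et2O), −78 °C → rt; aq. NH4Cl
Reagents that add atoms: methylmagnesium bromide C[Mg]Br
Why: Proposed new method: the magnesium phenoxide of 15 binds the tethered aldehyde through Mg, and its ortho carbon C8a adds to C1 (phenoxide-templated Friedel–Crafts hydroxyalkylation) to give the chelated salicyl alkoxide 16; Boc2O turns the C1 oxygen into a carbonate (17), which the phenoxide expels once MeMgBr is added, and the planar o-quinone methide 18 takes up methyl at C1 by 1,4-addition with rearomatisation. The closest known reaction types are the ortho-specific hydroxyalkylation of magnesium phenoxides with aldehydes and the low-temperature generation of o-quinone methides from Boc-activated salicyl alkoxides with Grignard capture, here merged into an intramolecular one-pot sequence. The only ring closed is the C1–C2–C3–C4–C4a–C8a carbocycle, by C1–C8a bond formation in a 6-exo-trig attack on the aldehyde C=O. The new stereocentre C1 is set in the methyl addition: both C1 epimers of 16 and 17 converge on 18, and MeMgBr should attack anti to the adjacent C2 silyloxy group (Felkin–Anh-type, bulky OTBS perpendicular to the methide), giving the 1,2-trans product (1S). The step needs regioselectivity for C8a over the para position C5, which is secured by delivery of the aldehyde through the Mg–O8 chelate that can reach only the ortho carbon; it also needs C-methylation at C1 rather than carbonyl addition, which follows from aromatisation of the o-quinone methide, and the protected C2 oxygen cannot direct a syn delivery.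

Step 10
Reactants: 19 bis-silyl tetralin phenol
Product: 20 (5S,7S,8S)-3-(hydroxymethyl)-8-methyl-5-[(2S)-6-methylhept-5-en-2-yl]-5,6,7,8-tetrahydronaphthalene-1,7-diol
Conditions: TBAF (3 equiv), THF, 0 °C → rt
Reagents that add atoms: none
Why: Fluoride-mediated cleavage of both silyl ethers (Si–F bond formation) without affecting the alkene or any stereocentre.

Step 11
Reactants: 20 triol
Product: 21 (5S,7S,8S)-3-(acetoxymethyl)-8-methyl-5-[(2S)-6-methylhept-5-en-2-yl]-5,6,7,8-tetrahydronaphthalene-1,7-diyl diacetate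
Conditions: Ac2O (6 equiv), pyridine, DMAP (cat.), CH2Cl2, rt
Reagents that add atoms: acetic anhydride CC(=O)OC(C)=O
Why: DMAP-catalysed acylation esterifies all three hydroxyl groups, so no differentiation is needed at this point.

Step 12
Reactants: 21 triacetate
Product: 22 [(5S,6S,8S)-6-acetoxy-4-hydroxy-5-methyl-8-[(2S)-6-methylhept-5-en-2-yl]-5,6,7,8-tetrahydronaphthalen-2-yl]methyl acetate (CNP0210401.1)
Conditions: pyrrolidine (1.1 equiv), CH2Cl2, 0 °C
Reagents that add atoms: none
Why: Chemoselective aminolysis: the aryl acetate, with its phenoxide leaving group, is far more electrophilic than the two alkyl acetates, so one equivalent of amine should free only the C8 phenol and give the target.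

**Compound list**

1 | (S)-citronellal, (3S)-3,7-dimethyloct-6-enal | O=CC[C@@H](C)CCC=C(C)C | starting material
2 | 1-[(1E,3S)-3,7-dimethylocta-1,6-dien-1-yl]piperidine | N1(/C=C/[C@@H](C)CCC=C(C)C)CCCCC1 | intermediate (not isolated)
3 | (2S)-2,6-dimethylhept-5-enal | O=C[C@@H](C)CCC=C(C)C | intermediate
4 | 1,1-dimethoxypropan-2-one | CC(=O)C(OC)OC | starting material
5 | (5S)-4-hydroxy-1,1-dimethoxy-5,9-dimethyldec-8-en-2-one (both C4 epimers) | COC(OC)C(=O)CC(O)[C@@H](C)CCC=C(C)C | intermediate (not isolated)
6 | (5S)-1,1-dimethoxy-5,9-dimethyl-2-oxodec-8-en-4-yl methanesulfonate (both C4 epimers) | COC(OC)C(=O)CC(OS(C)(=O)=O)[C@@H](C)CCC=C(C)C | intermediate (not isolated)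
7 | (3E,5S)-1,1-dimethoxy-5,9-dimethyldeca-3,8-dien-2-one | COC(OC)C(=O)/C=C/[C@@H](C)CCC=C(C)C | intermediate
8 | methyl 3-bromo-5-hydroxybenzoate | COC(=O)c1cc(O)cc(Br)c1 | starting material
9 | methyl 3-bromo-5-(methoxymethoxy)benzoate | COCOc1cc(Br)cc(c1)C(=O)OC | intermediate
10 | methyl 3-(methoxymethoxy)-5-(4,4,5,5-tetramethyl-1,3,2-dioxaborolan-2-yl)benzoate | COCOc1cc(cc(c1)C(=O)OC)B1OC(C)(C)C(C)(C)O1 | intermediate
11 | methyl 3-[(4S,5S)-1,1-dimethoxy-5,9-dimethyl-2-oxodec-8-en-4-yl]-5-(methoxymethoxy)benzoate | COC(=O)c1cc(OCOC)cc(c1)[C@H]([C@@H](C)CCC=C(C)C)CC(=O)C(OC)OC | intermediate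
12 | methyl 3-[(2S,4S,5S)-2-hydroxy-1,1-dimethoxy-5,9-dimethyldec-8-en-4-yl]-5-(methoxymethoxy)benzoate | COC(=O)c1cc(OCOC)cc(c1)[C@H]([C@@H](C)CCC=C(C)C)C[C@H](O)C(OC)OC | intermediate
13 | (2S,4S,5S)-4-[3-(hydroxymethyl)-5-(methoxymethoxy)phenyl]-1,1-dimethoxy-5,9-dimethyldec-8-en-2-ol | OCc1cc(OCOC)cc(c1)[C@H]([C@@H](C)CCC=C(C)C)C[C@H](O)C(OC)OC | intermediate
14 | bis-TBS ether of 13 (C2–OTBS, C19–OTBS; acetal and MOM ether intact) | CC(C)(C)[Si](C)(C)OCc1cc(OCOC)cc(c1)[C@H]([C@@H](C)CCC=C(C)C)C[C@H](O[Si](C)(C)C(C)(C)C)C(OC)OC | intermediate (not isolated)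
15 | (2S,4S,5S)-2-[(tert-butyldimethylsilyl)oxy]-4-[3-{[(tert-butyldimethylsilyl)oxy]methyl}-5-hydroxyphenyl]-5,9-dimethyldec-8-enal | CC(C)(C)[Si](C)(C)OCc1cc(O)cc(c1)[C@H]([C@@H](C)CCC=C(C)C)C[C@H](O[Si](C)(C)C(C)(C)C)C=O | intermediate
16 | (5S,7S)-7-[(tert-butyldimethylsilyl)oxy]-3-{[(tert-butyldimethylsilyl)oxy]methyl}-5-[(2S)-6-methylhept-5-en-2-yl]-5,6,7,8-tetrahydronaphthalene-1,8-diol (both C8 epimers; C8 here = C1 of the target) | CC(C)(C)[Si](C)(C)OCc1cc(O)c2c(c1)[C@H]([C@@H](C)CCC=C(C)C)C[C@H](O[Si](C)(C)C(C)(C)C)C2O | intermediate (not isolated)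
17 | tert-butyl (2S,4S)-2-[(tert-butyldimethylsilyl)oxy]-6-{[(tert-butyldimethylsilyl)oxy]methyl}-8-hydroxy-4-[(2S)-6-methylhept-5-en-2-yl]-1,2,3,4-tetrahydronaphthalen-1-yl carbonate (both C1 epimers) | CC(C)(C)[Si](C)(C)OCc1cc(O)c2c(c1)[C@H]([C@@H](C)CCC=C(C)C)C[C@H](O[Si](C)(C)C(C)(C)C)C2OC(=O)OC(C)(C)C | intermediate (not isolated)
18 | (5S,7S)-7-[(tert-butyldimethylsilyl)oxy]-3-{[(tert-butyldimethylsilyl)oxy]methyl}-5-[(2S)-6-methylhept-5-en-2-yl]-6,7-dihydronaphthalen-1(5H)-one (o-quinone methide) | CC(C)(C)[Si](C)(C)OCC1=CC(=O)C2=C[C@@H](O[Si](C)(C)C(C)(C)C)C[C@@H]([C@@H](C)CCC=C(C)C)C2=C1 | intermediate (not isolated)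
19 | (5S,7S,8S)-7-[(tert-butyldimethylsilyl)oxy]-3-{[(tert-butyldimethylsilyl)oxy]methyl}-8-methyl-5-[(2S)-6-methylhept-5-en-2-yl]-5,6,7,8-tetrahydronaphthalen-1-ol | CC(C)(C)[Si](C)(C)OCc1cc(O)c2c(c1)[C@H]([C@@H](C)CCC=C(C)C)C[C@H](O[Si](C)(C)C(C)(C)C)[C@H]2C | intermediate
20 | (5S,7S,8S)-3-(hydroxymethyl)-8-methyl-5-[(2S)-6-methylhept-5-en-2-yl]-5,6,7,8-tetrahydronaphthalene-1,7-diol | OCc1cc(O)c2c(c1)[C@H]([C@@H](C)CCC=C(C)C)C[C@H](O)[C@H]2C | intermediate
21 | (5S,7S,8S)-3-(acetoxymethyl)-8-methyl-5-[(2S)-6-methylhept-5-en-2-yl]-5,6,7,8-tetrahydronaphthalene-1,7-diyl diacetate | CC(=O)OCc1cc(OC(C)=O)c2c(c1)[C@H]([C@@H](C)CCC=C(C)C)C[C@H](OC(C)=O)[C@H]2C | intermediate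
22 | [(5S,6S,8S)-6-acetoxy-4-hydroxy-5-methyl-8-[(2S)-6-methylhept-5-en-2-yl]-5,6,7,8-tetrahydronaphthalen-2-yl]methyl acetate (CNP0210401.1) | CC(=O)OCc1cc(O)c2c(c1)[C@H]([C@@H](C)CCC=C(C)C)C[C@H](OC(C)=O)[C@H]2C | target

**Step count and risks**

Total step count: 12. Longest linear sequence: 10 steps (1 → 3 → 7 → 11 → 12 → 13 → 15 → 19 → 20 → 21 → 22, steps 1, 2 and 5–12; the arene branch 8 → 9 → 10 → 11 → … → 22 is equally long).

Steps most likely to fail:

1. Step 9 (Proposed new method). What may go wrong: enolisation and epimerisation of the α-silyloxy aldehyde at C2 before ring closure, untemplated attack at the para position, incomplete o-quinone methide formation in one flask, or weak facial discrimination in the methyl addition. The fallback sets out from 15 and uses known reactions stepwise. Condensation with phenylboronic acid (cat. propionic acid, toluene, azeotropic water removal) should give, ortho-specifically and without base, the isolable cyclic phenylboronate F1. Transesterification with propane-1,3-diol should free the salicyl alcohol 16, which is isolated. Boc2O/K2CO3 should acylate only the phenol to give the aryl tert-butyl carbonate F2. MeMgBr (−78 °C → rt) then triggers carbonate transfer, o-quinone methide formation and methyl capture, and the sequence comes back to the route at 19.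

2. Step 8. What may go wrong: incomplete cleavage of the aryl MOM ether, or desilylation and epimerisation of the α-silyloxy aldehyde under the silyl triflate conditions. The fallback sets out from 13 and frees the phenol first, under protic conditions, while C1 is still an acetal. HCl in MeOH (0 °C) should remove only the aryl MOM group to give the phenol triol F3. Excess TBSCl/imidazole should give the tris-silyl ether F4. TESOTf/2,4,6-collidine followed by water should unmask the aldehyde F5. Buffered TBAF/AcOH (1 equiv, 0 °C) should then cleave only the aryl silyl ether, and the sequence comes back to the route at 15.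

3. Step 1. What may go wrong: partial racemisation of the α-stereocentre of 3 through reversible enamine formation with residual piperidine during the oxidative cleavage. The fallback sets out from 1 and excises C1 without exposing 3 to amine. Proline-catalysed α-aminoxylation with nitrosobenzene, with NaBH4 reduction in the same flask, should give the anilinooxy alcohol F6. Zn/AcOH should cleave the N–O bond to the 1,2-diol F7. Neutral NaIO4 glycol cleavage then comes back to the route at 3.

**Further compounds**

F1 | step 9 | cyclic phenylboronate of 16 (2-phenyl-4H-1,3,2-benzodioxaborin bridging O8 and the C1 oxygen; both C1 epimers) | CC(C)(C)[Si](C)(C)OCc1cc2OB(c4ccccc4)OC3[C@@H](O[Si](C)(C)C(C)(C)C)C[C@@H]([C@@H](C)CCC=C(C)C)c(c1)c23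
F2 | step 9 | aryl tert-butyl carbonate of 16 (C8–O–Boc, C1–OH free; both C1 epimers) | CC(C)(C)[Si](C)(C)OCc1cc(OC(=O)OC(C)(C)C)c2c(c1)[C@H]([C@@H](C)CCC=C(C)C)C[C@H](O[Si](C)(C)C(C)(C)C)C2O
F3 | step 8 | (2S,4S,5S)-4-[3-hydroxy-5-(hydroxymethyl)phenyl]-1,1-dimethoxy-5,9-dimethyldec-8-en-2-ol | OCc1cc(O)cc(c1)[C@H]([C@@H](C)CCC=C(C)C)C[C@H](O)C(OC)OC
F4 | step 8 | tris-TBS ether of F3 | CC(C)(C)[Si](C)(C)OCc1cc(O[Si](C)(C)C(C)(C)C)cc(c1)[C@H]([C@@H](C)CCC=C(C)C)C[C@H](O[Si](C)(C)C(C)(C)C)C(OC)OC
F5 | step 8 | (2S,4S,5S)-2-[(tert-butyldimethylsilyl)oxy]-4-[3-[(tert-butyldimethylsilyl)oxy]-5-{[(tert-butyldimethylsilyl)oxy]methyl}phenyl]-5,9-dimethyldec-8-enal | CC(C)(C)[Si](C)(C)OCc1cc(O[Si](C)(C)C(C)(C)C)cc(c1)[C@H]([C@@H](C)CCC=C(C)C)C[C@H](O[Si](C)(C)C(C)(C)C)C=O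
F6 | step 1 | (3S)-3,7-dimethyl-2-[(phenylamino)oxy]oct-6-en-1-ol (C2 configuration immaterial) | OCC(ONc1ccccc1)[C@@H](C)CCC=C(C)C
F7 | step 1 | (3S)-3,7-dimethyloct-6-ene-1,2-diol (C2 configuration immaterial) | OCC(O)[C@@H](C)CCC=C(C)C
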